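**Strategy**

Everything rests on cutting the cis, trisubstituted C4=C5 alkene of the ten-membered carbocycle (C1–C10), the bond that lies between the C3 carbinol and the C6 lactone carbinol. Ring-closing metathesis between a vinyl group on C6 of the preformed trans-fused α-methylene lactone (C6, C7, C11, C12, O) and the C4 methylene of a 2-methylene-1,3-diol unit closes the macrocycle and sets the alkene geometry in a single operation. The precursor is an open-chain lactone that already carries all six stereocentres, the C8 angelate, the 1,10-epoxide and triethylsilyl ethers on O3 and O15; it comes from a zinc-mediated union of a C8 aldehyde with an enantiopure bromolactone.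

Key step: step 18

Numbering: germacrane numbering is used (ring C1–C10, C14 methyl on C10, C15 on C4, lactone carbons C11–C13).

Assumption: the zinc-mediated allylation is taken to follow the closed chair transition state of an E-locked allyl metal and to give the 8S (anti) alcohol, so the angelate is introduced with inversion.

Design remark: C1=C10 is converted into the 1,10-epoxide before ring closure, because a ruthenium carbene on C5 could otherwise close a strain-free cyclohexene onto C10 and expel the C1–C4/C15 half. This changes a spectator group only and leaves the carbon skeletons of the metathesis precursor and product as they are.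

**Route**

Step 1
Reactants: 1 but-3-yn-1-ol
Product: 2 1-[(but-3-yn-1-yloxy)methyl]-4-methoxybenzene
Conditions: NaH, PMBCl, Bu4NI (cat.), THF/DMF, 0 °C → rt
Reagents that add atoms: 4-methoxybenzyl chloride, COc1ccc(CCl)cc1
Why: Williamson etherification, in which NaH deprotonates only the hydroxyl (far more acidic than the alkyne C–H) and the alkoxide displaces chloride from the benzylic halide.

Step 2
Reactants: 2 1-[(but-3-yn-1-yloxy)methyl]-4-methoxybenzene
Product: 5 (2E)-5-[(4-methoxybenzyl)oxy]-3-methylpent-2-en-1-ol, via alkenyldimethylalane 3 (not isolated), via lithium alkenylalanate 4 (not isolated)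
Conditions: Me3Al, Cp2ZrCl2 (25 mol %), CH2Cl2, 0 °C → rt; volatiles removed; n-BuLi, THF, −78 °C; (CH2O)n, −78 °C → rt
Reagents that add atoms: trimethylaluminium, C[Al](C)C; formaldehyde (as paraformaldehyde), C=O
Why: Negishi zirconium-catalysed carboalumination adds methyl and aluminium syn across the alkyne with aluminium on the terminal carbon, which fixes the E geometry of the future C1=C10 alkene, and the more nucleophilic alanate then adds to formaldehyde with retention to install C2 as a primary allylic alcohol.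

Step 3
Reactants: 5 (2E)-5-[(4-methoxybenzyl)oxy]-3-methylpent-2-en-1-ol
Product: 6 1-({[(3E)-5-bromo-3-methylpent-3-en-1-yl]oxy}methyl)-4-methoxybenzene
Conditions: CBr4, PPh3, CH2Cl2, 0 °C
Reagents that add atoms: carbon tetrabromide, BrC(Br)(Br)Br
Why: Appel bromination of a primary allylic alcohol proceeds by SN2 displacement of the oxyphosphonium group at the unhindered CH2, so the alkene geometry is untouched.

Step 4
Reactants: 7 2,2-dimethyl-1,3-dioxan-5-one; 8 (S)-1-amino-2-(methoxymethyl)pyrrolidine (SAMP)
Product: 9 (2S)-N-(2,2-dimethyl-1,3-dioxan-5-ylidene)-2-(methoxymethyl)pyrrolidin-1-amine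
Conditions: benzene, reflux (Dean–Stark)
Reagents that add atoms: none
Why: Hydrazone condensation of the ketone with the 1,1-disubstituted hydrazine is driven to completion by azeotropic removal of water.

Step 5
Reactants: 9 (2S)-N-(2,2-dimethyl-1,3-dioxan-5-ylidene)-2-(methoxymethyl)pyrrolidin-1-amine; 6 1-({[(3E)-5-bromo-3-methylpent-3-en-1-yl]oxy}methyl)-4-methoxybenzene
Product: 12 (4S)-4-[(2E)-5-[(4-methoxybenzyl)oxy]-3-methylpent-2-en-1-yl]-2,2-dimethyl-1,3-dioxan-5-one, via lithium azaenolate 10 (not isolated), via alkylated SAMP hydrazone 11 (not isolated)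
Conditions: t-BuLi, THF, −78 °C; 6, −100 °C → rt; then sat. aq. (CO2H)2, Et2O, rt
Reagents that add atoms: water, O
Why: Enders SAMP-hydrazone alkylation, in which the lithium azaenolate is chelated by the methoxymethyl arm so that the allylic bromide enters from the open face in the same sense as in SAMP alkylations of other cyclic ketones, which should set C3 as S, and biphasic oxalic acid hydrolysis then releases the ketone without epimerisation while the acetonide and the PMB ether stay intact.

Step 6
Reactants: 12 (4S)-4-[(2E)-5-[(4-methoxybenzyl)oxy]-3-methylpent-2-en-1-yl]-2,2-dimethyl-1,3-dioxan-5-one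
Product: 13 (4S)-4-[(2E)-5-[(4-methoxybenzyl)oxy]-3-methylpent-2-en-1-yl]-2,2-dimethyl-5-methylidene-1,3-dioxane
Conditions: Ph3PCH3Br, KOtBu, THF, −78 → 0 °C
Reagents that add atoms: methyltriphenylphosphonium bromide, C[P+](c1ccccc1)(c1ccccc1)c1ccccc1.[Br-]
Why: Wittig methylenation of the electrophilic α,α′-dialkoxy ketone is fast at low temperature, which should keep enolisation and hence epimerisation at C3 from competing, and it creates the C4 methylene that later takes part in the ring closure.

Step 7
Reactants: 13 (4S)-4-[(2E)-5-[(4-methoxybenzyl)oxy]-3-methylpent-2-en-1-yl]-2,2-dimethyl-5-methylidene-1,3-dioxane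
Product: 14 (3S,5E)-8-[(4-methoxybenzyl)oxy]-6-methyl-2-methylideneoct-5-ene-1,3-diol
Conditions: AcOH/THF/H2O (3:1:1), 40 °C
Reagents that add atoms: none
Why: Acid-catalysed acetal hydrolysis removes the isopropylidene group, while the PMB ether and the trisubstituted alkene are stable to aqueous acetic acid.

Step 8
Reactants: 14 (3S,5E)-8-[(4-methoxybenzyl)oxy]-6-methyl-2-methylideneoct-5-ene-1,3-diol
Product: 15 (3S,5E)-8-[(4-methoxybenzyl)oxy]-6-methyl-2-methylidene-1,3-bis(triethylsilyloxy)oct-5-ene
Conditions: TESCl, imidazole, DMF, 0 °C → rt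
Reagents that add atoms: chlorotriethylsilane, CC[Si](Cl)(CC)CC
Why: Silylation with a chlorosilane and imidazole protects the primary C15 and the secondary allylic C3 hydroxyl as small ethers that should survive the later zinc, Mitsunobu, dioxirane and ruthenium steps and are removed last by fluoride under near-neutral conditions.

Step 9
Reactants: 15 (3S,5E)-8-[(4-methoxybenzyl)oxy]-6-methyl-2-methylidene-1,3-bis(triethylsilyloxy)oct-5-ene
Product: 16 (3E,6S)-3-methyl-6-(triethylsilyloxy)-7-[(triethylsilyloxy)methyl]octa-3,7-dien-1-ol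
Conditions: DDQ, CH2Cl2/pH 7 phosphate buffer (10:1), 0 °C
Reagents that add atoms: none
Why: Oxidative PMB cleavage with DDQ proceeds through the benzylic oxocarbenium ion and water and, under buffering, leaves silyl ethers and unactivated alkenes untouched.

Step 10
Reactants: 16 (3E,6S)-3-methyl-6-(triethylsilyloxy)-7-[(triethylsilyloxy)methyl]octa-3,7-dien-1-ol
Product: 17 (3E,6S)-3-methyl-6-(triethylsilyloxy)-7-[(triethylsilyloxy)methyl]octa-3,7-dienal
Conditions: Dess–Martin periodinane, NaHCO3, CH2Cl2, 0 °C; used crude at once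
Reagents that add atoms: none
Why: Dess–Martin oxidation under bicarbonate buffering should give the β,γ-unsaturated C8 aldehyde without acid- or base-induced migration of C1=C10 into conjugation.

Step 11
Reactants: 18 acrolein; 19 tert-butyldimethyl(prop-2-yn-1-yloxy)silane
Product: 21 (3R)-6-[(tert-butyldimethylsilyl)oxy]hex-1-en-4-yn-3-ol, via methyl(alkynyl)zinc 20 (not isolated)
Conditions: Me2Zn, (S,S)-ProPhenol (10 mol %), Ph3PO (20 mol %), toluene, 0 °C
Reagents that add atoms: none
Why: ProPhenol/dimethylzinc asymmetric alkynylation, in which the dinuclear zinc complex binds both the alkynylzinc and the enal and delivers the alkynyl group to one carbonyl face in a 1,2-fashion, which sets C6, the ligand antipode being the one chosen to give the R carbinol.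

Step 12
Reactants: 21 (3R)-6-[(tert-butyldimethylsilyl)oxy]hex-1-en-4-yn-3-ol
Product: 23 (3R,4Z)-6-[(tert-butyldimethylsilyl)oxy]-5-iodohexa-1,4-dien-3-ol, via cyclic sodium alkenylaluminate 22 (not isolated)
Conditions: NaAlH2(OCH2CH2OMe)2, THF, −20 → 0 °C; then I2, THF, −78 °C
Reagents that add atoms: iodine, II
Why: Hydroxyl-directed trans-hydroalumination of the propargylic alcohol places hydride on the proximal carbon C7 and aluminium on the distal carbon C11 in a five-membered aluminate, and iodinolysis with retention gives the Z vinyl iodide with C6 and iodine cis, the low temperature keeping the aluminate from expelling the silyloxy group.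

Step 13
Reactants: 23 (3R,4Z)-6-[(tert-butyldimethylsilyl)oxy]-5-iodohexa-1,4-dien-3-ol
Product: 26 (5R)-3-{[(tert-butyldimethylsilyl)oxy]methyl}-5-ethenylfuran-2(5H)-one, via dilithio alkoxide 24 (not isolated), via hydroxy acid 25 (not isolated)
Conditions: t-BuLi (3 equiv), Et2O, −78 °C; CO2, −78 → 0 °C; then 1 M HCl, 0 °C
Reagents that add atoms: carbon dioxide, O=C=O
Why: Iodine–lithium exchange with retention of alkene geometry followed by carboxylation gives the Z γ-hydroxy acid, which lactonises on acidification, and because the butenolide is never exposed to base its acidic, doubly activated C6–H is not removed and C6 should keep its configuration.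

Step 14
Reactants: 26 (5R)-3-{[(tert-butyldimethylsilyl)oxy]methyl}-5-ethenylfuran-2(5H)-one
Product: 27 (5R)-3-(bromomethyl)-5-ethenylfuran-2(5H)-one
Conditions: Ph3PBr2, CH2Cl2, 0 °C → rt
Reagents that add atoms: dibromotriphenylphosphorane, BrP(Br)(c1ccccc1)(c1ccccc1)c1ccccc1
Why: Direct conversion of a primary allylic silyl ether into the bromide with a bromophosphonium reagent (activation of oxygen, loss of the silyl bromide, SN2 by bromide) is neutral and avoids the basic fluoride that would endanger C6.

Step 15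
Reactants: 27 (5R)-3-(bromomethyl)-5-ethenylfuran-2(5H)-one; 17 (3E,6S)-3-methyl-6-(triethylsilyloxy)-7-[(triethylsilyloxy)methyl]octa-3,7-dienal
Product: 29 (4R,5R)-5-ethenyl-4-[(1S,3E,6S)-1-hydroxy-3-methyl-6-(triethylsilyloxy)-7-[(triethylsilyloxy)methyl]octa-3,7-dien-1-yl]-3-methylideneoxolan-2-one, via allylzinc bromide 28 (not isolated)
Conditions: Zn dust, THF/sat. aq. NH4Cl (2:1), 0 °C → rt
Reagents that add atoms: none
Why: Zinc-mediated Barbier allylation, in which the allylzinc adds through its γ-carbon C7 (restoring the exocyclic methylene) on the butenolide face opposite the C6 vinyl group to give the trans lactone, and the Zimmerman–Traxler chair of this E-locked allyl unit with the aldehyde chain equatorial gives the anti adduct, that is 8S.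

Step 16
Reactants: 29 (4R,5R)-5-ethenyl-4-[(1S,3E,6S)-1-hydroxy-3-methyl-6-(triethylsilyloxy)-7-[(triethylsilyloxy)methyl]octa-3,7-dien-1-yl]-3-methylideneoxolan-2-one; 30 angelic acid
Product: 31 (1R,3E,6S)-1-[(2R,3R)-2-ethenyl-4-methylidene-5-oxooxolan-3-yl]-3-methyl-6-(triethylsilyloxy)-7-[(triethylsilyloxy)methyl]octa-3,7-dien-1-yl (2Z)-2-methylbut-2-enoate
Conditions: PPh3, DIAD (betaine preformed at 0 °C), toluene, 0 °C → rt
Reagents that add atoms: none
Why: Mitsunobu esterification activates the C8 hydroxyl as an oxyphosphonium ion that angelate displaces in an SN2 step, so the ester is formed with inversion to 8R in one operation, and because the acid is never turned into an acylating agent the Z geometry of the angelate is not at risk.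

Step 17
Reactants: 31 (1R,3E,6S)-1-[(2R,3R)-2-ethenyl-4-methylidene-5-oxooxolan-3-yl]-3-methyl-6-(triethylsilyloxy)-7-[(triethylsilyloxy)methyl]octa-3,7-dien-1-yl (2Z)-2-methylbut-2-enoate
Product: 32 (1R)-1-[(2R,3R)-2-ethenyl-4-methylidene-5-oxooxolan-3-yl]-2-[(2R,3R)-2-methyl-3-{(2S)-2-(triethylsilyloxy)-3-[(triethylsilyloxy)methyl]but-3-en-1-yl}oxiran-2-yl]ethyl (2Z)-2-methylbut-2-enoate
Conditions: D-fructose-derived Shi ketone (30 mol %), KHSO5 (as 2KHSO5·KHSO4·K2SO4), K2CO3, Bu4NHSO4, MeCN/(MeO)2CH2/aq. Na2B4O7–Na2EDTA, 0 °C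
Reagents that add atoms: potassium peroxymonosulfate, [K+].[O-]S(=O)(=O)OO
Why: Shi asymmetric epoxidation, in which the chiral dioxirane transfers oxygen through a spiro transition state to one face of the E-trisubstituted C1=C10 alkene in the sense that this ketone shows for trans and trisubstituted alkenes, which corresponds to 1R,10R, while the vinyl group, the doubly oxygen-flanked C4 methylene, the α-methylene lactone and the angelate are too electron-poor or wrongly substituted to react.

Step 18
Reactants: 32 (1R)-1-[(2R,3R)-2-ethenyl-4-methylidene-5-oxooxolan-3-yl]-2-[(2R,3R)-2-methyl-3-{(2S)-2-(triethylsilyloxy)-3-[(triethylsilyloxy)methyl]but-3-en-1-yl}oxiran-2-yl]ethyl (2Z)-2-methylbut-2-enoate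
Product: 33 (1R,3S,4Z,6R,7R,8R,10R)-8-angeloyloxy-1,10-epoxy-3,15-bis(triethylsilyloxy)germacra-4,11(13)-dien-12,6-olide
Conditions: second-generation Hoveyda–Grubbs catalyst RuCl2(H2IMes)(=CH-C6H4-2-O-i-Pr) (15 mol %, in portions), 1,4-benzoquinone (10 mol %), toluene (1 mM), 80 °C, argon sparge
Reagents that add atoms: none
Why: The ruthenium alkylidene first exchanges with the unhindered monosubstituted C5 vinyl group, the resulting C5 carbene adds [2+2] across the 1,1-disubstituted C4 methylene, and the ruthenacyclobutane cycloreverts with loss of ethylene, which the sparge removes, leaving the C4=C5 bond. The closest known reaction type is ring-closing metathesis to ten-membered carbocycles that contain a trisubstituted cis alkene. The ring C1–C10 is closed in the endocyclic sense, both alkene carbons ending up in the ring and the two terminal CH2 groups being lost, under high dilution so that closure outruns cross-metathesis at C5. No stereocentre is created; the new stereo-element is the alkene geometry, which the medium ring controls, since with the trans epoxide at C1/C10 and the trans lactone at C6/C7 already in the chain the cis ruthenacycle should be the less strained one and cis is also the geometry expected if secondary metathesis equilibrates the product. Chemoselectivity among four alkenes is needed and is secured by the substrate: the α-methylene lactone and the angelate are electron-poor and hindered, and C1=C10, which could have closed a six-membered ring onto C10, is already masked as the epoxide. The triethylsilyl ethers keep the C3 hydroxyl from ruthenium-hydride isomerisation to a ketone and are small enough to leave the C4 methylene accessible.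

Step 19
Reactants: 33 (1R,3S,4Z,6R,7R,8R,10R)-8-angeloyloxy-1,10-epoxy-3,15-bis(triethylsilyloxy)germacra-4,11(13)-dien-12,6-olide
Product: 34 (1R,3S,4Z,6R,7R,8R,10R)-8-angeloyloxy-1,10-epoxy-3,15-dihydroxygermacra-4,11(13)-dien-12,6-olide (CNP0187917.1)
Conditions: HF·pyridine, pyridine, THF, 0 °C
Reagents that add atoms: none
Why: Fluoride-mediated desilylation with pyridine-buffered HF·pyridine cleaves both triethylsilyl ethers under conditions mild enough to spare the epoxide, the α-methylene lactone and the angelate.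

**Compound list**

1 | but-3-yn-1-ol | C#CCCO | starting material
2 | 1-[(but-3-yn-1-yloxy)methyl]-4-methoxybenzene | C#CCCOCc1ccc(OC)cc1 | intermediate
3 | {(1E)-4-[(4-methoxybenzyl)oxy]-2-methylbut-1-en-1-yl}dimethylalane | C[Al](C)/C=C(\C)CCOCc1ccc(OC)cc1 | intermediate
4 | lithium butyl{(1E)-4-[(4-methoxybenzyl)oxy]-2-methylbut-1-en-1-yl}dimethylaluminate | [Li+].CCCC[Al-](C)(C)/C=C(\C)CCOCc1ccc(OC)cc1 | intermediate
5 | (2E)-5-[(4-methoxybenzyl)oxy]-3-methylpent-2-en-1-ol | OC/C=C(\C)CCOCc1ccc(OC)cc1 | intermediate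
6 | 1-({[(3E)-5-bromo-3-methylpent-3-en-1-yl]oxy}methyl)-4-methoxybenzene | BrC/C=C(\C)CCOCc1ccc(OC)cc1 | intermediate
7 | 2,2-dimethyl-1,3-dioxan-5-one | CC1(C)OCC(=O)CO1 | starting material
8 | (S)-1-amino-2-(methoxymethyl)pyrrolidine (SAMP) | COC[C@@H]1CCCN1N | starting material
9 | (2S)-N-(2,2-dimethyl-1,3-dioxan-5-ylidene)-2-(methoxymethyl)pyrrolidin-1-amine | COC[C@@H]1CCCN1N=C1COC(C)(C)OC1 | intermediate
10 | lithium azaenolate of 9 | [Li+].COC[C@@H]1CCCN1[N-]C1=COC(C)(C)OC1 | intermediate
11 | (2S)-N-{(4S)-4-[(2E)-5-[(4-methoxybenzyl)oxy]-3-methylpent-2-en-1-yl]-2,2-dimethyl-1,3-dioxan-5-ylidene}-2-(methoxymethyl)pyrrolidin-1-amine | COC[C@@H]1CCCN1N=C1COC(C)(C)O[C@H]1C/C=C(\C)CCOCc1ccc(OC)cc1 | intermediate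
12 | (4S)-4-[(2E)-5-[(4-methoxybenzyl)oxy]-3-methylpent-2-en-1-yl]-2,2-dimethyl-1,3-dioxan-5-one | CC1(C)OCC(=O)[C@H](C/C=C(\C)CCOCc2ccc(OC)cc2)O1 | intermediate
13 | (4S)-4-[(2E)-5-[(4-methoxybenzyl)oxy]-3-methylpent-2-en-1-yl]-2,2-dimethyl-5-methylidene-1,3-dioxane | CC1(C)OCC(=C)[C@H](C/C=C(\C)CCOCc2ccc(OC)cc2)O1 | intermediate
14 | (3S,5E)-8-[(4-methoxybenzyl)oxy]-6-methyl-2-methylideneoct-5-ene-1,3-diol | OCC(=C)[C@@H](O)C/C=C(\C)CCOCc1ccc(OC)cc1 | intermediate
15 | (3S,5E)-8-[(4-methoxybenzyl)oxy]-6-methyl-2-methylidene-1,3-bis(triethylsilyloxy)oct-5-ene | CC[Si](CC)(CC)OCC(=C)[C@@H](O[Si](CC)(CC)CC)C/C=C(\C)CCOCc1ccc(OC)cc1 | intermediate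
16 | (3E,6S)-3-methyl-6-(triethylsilyloxy)-7-[(triethylsilyloxy)methyl]octa-3,7-dien-1-ol | CC[Si](CC)(CC)OCC(=C)[C@@H](O[Si](CC)(CC)CC)C/C=C(\C)CCO | intermediate
17 | (3E,6S)-3-methyl-6-(triethylsilyloxy)-7-[(triethylsilyloxy)methyl]octa-3,7-dienal | CC[Si](CC)(CC)OCC(=C)[C@@H](O[Si](CC)(CC)CC)C/C=C(\C)CC=O | intermediate
18 | acrolein | C=CC=O | starting material
19 | tert-butyldimethyl(prop-2-yn-1-yloxy)silane | C#CCO[Si](C)(C)C(C)(C)C | starting material
20 | {3-[(tert-butyldimethylsilyl)oxy]prop-1-yn-1-yl}(methyl)zinc | C[Zn]C#CCO[Si](C)(C)C(C)(C)C | intermediate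
21 | (3R)-6-[(tert-butyldimethylsilyl)oxy]hex-1-en-4-yn-3-ol | C=C[C@@H](O)C#CCO[Si](C)(C)C(C)(C)C | intermediate
22 | sodium (5R)-3-{[(tert-butyldimethylsilyl)oxy]methyl}-5-ethenyl-2,2-bis(2-methoxyethoxy)-2,5-dihydro-1,2-oxaaluminol-2-uide | [Na+].C=C[C@H]1O[Al-](OCCOC)(OCCOC)C(CO[Si](C)(C)C(C)(C)C)=C1 | intermediate
23 | (3R,4Z)-6-[(tert-butyldimethylsilyl)oxy]-5-iodohexa-1,4-dien-3-ol | C=C[C@@H](O)/C=C(\I)CO[Si](C)(C)C(C)(C)C | intermediate
24 | dilithium species from 23 (C6 alkoxide, C11 vinyllithium, Z) | [Li+].C=C[C@@H]([O-])/C=C(\[Li])CO[Si](C)(C)C(C)(C)C | intermediate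
25 | (2Z,4R)-2-{[(tert-butyldimethylsilyl)oxy]methyl}-4-hydroxyhexa-2,5-dienoic acid | C=C[C@@H](O)/C=C(\C(=O)O)CO[Si](C)(C)C(C)(C)C | intermediate
26 | (5R)-3-{[(tert-butyldimethylsilyl)oxy]methyl}-5-ethenylfuran-2(5H)-one | C=C[C@H]1OC(=O)C(CO[Si](C)(C)C(C)(C)C)=C1 | intermediate
27 | (5R)-3-(bromomethyl)-5-ethenylfuran-2(5H)-one | C=C[C@H]1OC(=O)C(CBr)=C1 | intermediate
28 | bromo{[(5R)-5-ethenyl-2-oxo-2,5-dihydrofuran-3-yl]methyl}zinc | C=C[C@H]1OC(=O)C(C[Zn]Br)=C1 | intermediate
29 | (4R,5R)-5-ethenyl-4-[(1S,3E,6S)-1-hydroxy-3-methyl-6-(triethylsilyloxy)-7-[(triethylsilyloxy)methyl]octa-3,7-dien-1-yl]-3-methylideneoxolan-2-one | C=C1C(=O)O[C@H](C=C)[C@H]1[C@@H](O)C/C(C)=C/C[C@H](O[Si](CC)(CC)CC)C(=C)CO[Si](CC)(CC)CC | intermediate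
30 | angelic acid, (2Z)-2-methylbut-2-enoic acid | C/C=C(/C)C(=O)O | starting material
31 | (1R,3E,6S)-1-[(2R,3R)-2-ethenyl-4-methylidene-5-oxooxolan-3-yl]-3-methyl-6-(triethylsilyloxy)-7-[(triethylsilyloxy)methyl]octa-3,7-dien-1-yl (2Z)-2-methylbut-2-enoate | C=C1C(=O)O[C@H](C=C)[C@H]1[C@H](OC(=O)/C(C)=C\C)C/C(C)=C/C[C@H](O[Si](CC)(CC)CC)C(=C)CO[Si](CC)(CC)CC | intermediate
32 | (1R)-1-[(2R,3R)-2-ethenyl-4-methylidene-5-oxooxolan-3-yl]-2-[(2R,3R)-2-methyl-3-{(2S)-2-(triethylsilyloxy)-3-[(triethylsilyloxy)methyl]but-3-en-1-yl}oxiran-2-yl]ethyl (2Z)-2-methylbut-2-enoate | C=C1C(=O)O[C@H](C=C)[C@H]1[C@H](OC(=O)/C(C)=C\C)C[C@@]2(C)O[C@@H]2C[C@H](O[Si](CC)(CC)CC)C(=C)CO[Si](CC)(CC)CC | intermediate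
33 | (1R,3S,4Z,6R,7R,8R,10R)-8-angeloyloxy-1,10-epoxy-3,15-bis(triethylsilyloxy)germacra-4,11(13)-dien-12,6-olide | C=C1C(=O)O[C@@H]2/C=C(/CO[Si](CC)(CC)CC)[C@@H](O[Si](CC)(CC)CC)C[C@H]3O[C@]3(C)C[C@@H](OC(=O)/C(C)=C\C)[C@@H]12 | intermediate
34 | (1R,3S,4Z,6R,7R,8R,10R)-8-angeloyloxy-1,10-epoxy-3,15-dihydroxygermacra-4,11(13)-dien-12,6-olide (CNP0187917.1) | C=C1C(=O)O[C@@H]2/C=C(/CO)[C@@H](O)C[C@H]3O[C@]3(C)C[C@@H](OC(=O)/C(C)=C\C)[C@@H]12 | target

**Step count and risk**

Total: 19 steps. Longest linear sequence: 14 steps (1, 2, 3, 5–10, 15–19) from but-3-yn-1-ol.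

Steps most likely to fail:

Step 18 (ring-closing metathesis). The process at risk is slow engagement of the silyl-flanked C4 methylene, so that intermolecular metathesis at the C5 vinyl group (oligomerisation) outruns closure, or partial formation of the trans C4=C5 isomer. The fallback sets out from 32. Both triethylsilyl ethers are removed first (HF·pyridine, pyridine, THF, 0 °C) to give the seco epoxy diol F1. A free allylic hydroxyl at C3 is known to accelerate metathesis at the neighbouring alkene, and the unprotected 2-methylene-1,3-diol is far less shielded. Closure of F1 with the same ruthenium carbene in dilute toluene should therefore lead directly to 34, where the fallback rejoins the route.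

Step 16 (Mitsunobu inversion). The process at risk is sluggish displacement at the branched C8 oxyphosphonium centre with competing elimination towards C7 or C9, or addition of the phosphine to the α-methylene lactone. The fallback sets out from 29. The alcohol is converted into the C8 methanesulfonate F2 (Ms2O, pyridine, CH2Cl2, 0 °C). F2 is then displaced with caesium angelate F3 (made from 30 and Cs2CO3; 18-crown-6, toluene, 60 °C). This is an SN2 inversion by a poorly solvated carboxylate that needs neither phosphine nor azo reagent, and it returns to the route at 31.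

Step 17 (Shi epoxidation). The process at risk is insufficient facial selectivity on the flexible chain, or attack of the basic oxidising medium on the α-methylene lactone. The fallback sets out from 31. The ring is closed first by metathesis of the pentaene itself (same catalyst, high dilution) to give the 1(10)E,4Z macrocycle F4, accepting the competing six-membered closure onto C10. C1=C10 is the only electron-rich and strained alkene of F4. It is then epoxidised with mCPBA (NaHCO3, CH2Cl2, 0 °C) from its exposed outer face under the conformational control of the ten-membered ring, which is expected to give the same 1R,10R epoxide, so the fallback rejoins the route at 33.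

**Further compounds**

F1 | step 18 | (1R)-1-[(2R,3R)-2-ethenyl-4-methylidene-5-oxooxolan-3-yl]-2-[(2R,3R)-3-{(2S)-2-hydroxy-3-(hydroxymethyl)but-3-en-1-yl}-2-methyloxiran-2-yl]ethyl (2Z)-2-methylbut-2-enoate | C=C1C(=O)O[C@H](C=C)[C@H]1[C@H](OC(=O)/C(C)=C\C)C[C@@]2(C)O[C@@H]2C[C@H](O)C(=C)CO
F2 | step 16 | (1S,3E,6S)-1-[(2R,3S)-2-ethenyl-4-methylidene-5-oxooxolan-3-yl]-3-methyl-6-(triethylsilyloxy)-7-[(triethylsilyloxy)methyl]octa-3,7-dien-1-yl methanesulfonate | C=C1C(=O)O[C@H](C=C)[C@H]1[C@@H](OS(C)(=O)=O)C/C(C)=C/C[C@H](O[Si](CC)(CC)CC)C(=C)CO[Si](CC)(CC)CC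
F3 | step 16 | caesium (2Z)-2-methylbut-2-enoate | [Cs+].C/C=C(/C)C(=O)[O-]
F4 | step 17 | (1(10)E,3S,4Z,6R,7R,8R)-8-angeloyloxy-3,15-bis(triethylsilyloxy)germacra-1(10),4,11(13)-trien-12,6-olide | C=C1C(=O)O[C@@H]2/C=C(/CO[Si](CC)(CC)CC)[C@@H](O[Si](CC)(CC)CC)C/C=C(\C)C[C@@H](OC(=O)/C(C)=C\C)[C@@H]12
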